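The earlier runs and the new flask stem from a simulated flask from invented constants.

The meeting opened on a proposed invariant: free acid stays at its charge. The ochre flask was on the table, and the question concerned 6.0 h.

| setting | ochre | violet | flask |
|---|---|---|---|
| starting material | 0.050 M (fed, over 5.0 h) | 0.050 M (fed, over 5.0 h) | 0.050 M (fed, over 5.0 h) |
| acid | 5 mM | 5 mM | 5.00 mM |
| protic impurity | 0.010 M | 0.0050 M | 0.0100 M |
| remark | the very flask that is asked about, followed so far | run made earlier |  |
| time |  |  | 6.0 h |

ochre run (percent of the starting material charged)

| time / min | starting material / % | target / % |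
|---|---|---|
| 6.00 | 2.0 | 0.2 |
| 10.0 | 3.4 | 0.7 |
| 15.0 | 3.9 | 1.2 |
| 25.0 | 6.4 | 0.6 |
| 40.0 | 8.6 | 3.0 |
| 80.0 | 11.5 | 9.3 |

violet run (percent of the starting material charged)

| time / h | starting material / % | target / % |
|---|---|---|
| 0.500 | 7.6 | 2.3 |
| 0.833 | 9.7 | 4.4 |
| 1.33 | 11.0 | 9.6 |
| 2.00 | 11.9 | 16.8 |
| 4.00 | 13.3 | 39.3 |
| 6.00 | 6.6 | 60.5 |

(readings scatter by 0.5 percentage points)

- part of the starting material that has reacted at 6.0 h
- pH of the solution at 6.0 h

- acid is the free proton; pH is minus the decimal logarithm of its molar concentration
- what has gone from starting material into another species counts as reacted, even if it can come back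
- percentages count the whole charge, also what has not yet gone in
- a reading or a percentage of target counts all its forms, free or not
- a reading of starting material is of its free form alone

The first speaker wrote the balance of the acid, the smallest charge: free acid equals 5.00 mM minus whatever the reaction keeps, plus whatever it gives. She proposed to test this on target formation per unit of free starting material.

The second speaker read k′ = 0.893 h⁻¹ from the violet run between 2.00 h and 4.00 h. This is the hourly gain of target per unit of free starting material, a pseudo-first-order constant.

The third speaker read 0.940 h⁻¹ from the ochre run between 40.0 min and 80.0 min. That run holds twice the protic impurity of the violet run. Given the scatter, the meeting treated the two readings as alike and took the acid as returned.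

My own reckoning assumes that the extra protic impurity of the ochre flask changes nothing, and carries violet's free starting material at 6.00 h, 6.6 %, over to the ochre flask. That gives 93.4 % reacted, with the pH of the charged acid.

The forecast gives 93.4 % reacted (90.5 % to 95 %) and pH 2.3 (2.25 to 2.6). Its ground for the pH: “This means the acid stays near 5 mM and is not visibly consumed.”

The flask gives 93.0 % reacted and pH 2.30, with acid at 101 % of its charge at 6.00 h.

    starting material + target ⇌ idle adduct, settled at all times (K = 202 L mol⁻¹)
    starting material + acid → weak acid + acid + target (k = 174 L mol⁻¹ h⁻¹)
    weak acid ⇌ conjugate base + acid, settled at all times (K = 7.90 × 10⁻⁶ M)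
    starting material ⇌ dormant form (K = 18.0, k = 0.0791 h⁻¹)
    starting material → weak acid + target (k = 0.0271 h⁻¹)
    starting material + protic impurity → quenched substrate (k = 9.61 L mol⁻¹ h⁻¹)

With 7.0 % of free starting material, k′ gives an outflow to target of 0.0622 h⁻¹, as a fraction of the charge.

A neighbour flask holds more acid, 0.020 M. Scaling k′ with acid gives 3.57 h⁻¹. Supposing the same outflow, that leaves 1.75 % free, so 98.2 % reacted. The neighbour flask computes to 1.9 % free and 98.1 % reacted.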